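**Assumption:** the SMILES is taken at face value, numbered as 6,7-dihydro-5H-cyclopenta[c]pyridine (N2, side chain on C3, carbinol C5, acetate carbon C6, ketone C7). This gives (5R,6S) in the ring, with 5-OH trans to 6-OAc, and (1E,3E,5S) in the side chain. (R)-Lactic acid, 2,5-dibromopyridine, (S)-2-methylbutan-1-ol, methyl chlorooxoacetate and ylide 16 are taken as purchased.

## The problem

1. The target 25 is a pyridine fused through C4a–C7a to a fully substituted five-membered carbocycle in which three consecutive carbons are oxidised: C5 (tertiary OH and CO2Me), C6 (methyl and OAc) and the C7 ketone.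
2. C5 and C6 are adjacent tetrasubstituted stereocentres. Neither carries hydrogen, so nothing can be corrected by epimerisation, and both must be set relative to each other and in the absolute sense.
3. The side-chain stereocentre (5S) is too remote to control the ring, so it needs its own source and a convergent junction.
4. The C5–OH/C7=O pair is an aldol. A C5 alkoxide can cleave C5–C6, and the enolate formed is planar at C6, so both ring stereocentres would be lost together.
5. Two tertiary hydroxyl groups must be told apart, since only O6 is acetylated. In any open-chain or cis-diol intermediate the acetyl group could migrate.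
6. The (1E,3E)-diene on an electron-poor pyridine argues for a late, neutral introduction.
7. The feature that makes the key step possible is a double correspondence. C6 with its methyl group, its oxygen and C7 is the α-carbon, hydroxyl and carboxyl of lactic acid, and C5 is the ketone carbon of an oxalyl unit. C4a (para to N) and C7a (meta to N) are the acidic C4–H and the exchangeable C5–Br of 2,5-dibromopyridine, whose C2–Br remains for the side chain.

## Retrosynthesis

**25 ⇒ 24 ⇒ 14 + 21 (C3–C1' bond).** The silyl ether 24 is the last intermediate, and the bond between the pyridine C3 and the diene is cut before it. Cutting here rather than inside the diene keeps both double-bond geometries in one small fragment, enyne 21, and keeps the diene away from all organolithium chemistry. The bromide 14 is much simpler than 24. The forward reaction must be neutral: hydrozirconation of 21 and a Negishi coupling at the C–Br bond next to nitrogen.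

**14 ⇒ 13 (O6–acetyl bond).** The acetyl group is put on when O6–H is the only free hydroxyl, with O5 still silylated. This avoids a selective acylation of a diol. The trans arrangement of O5 and O6 on the ring rules out migration afterwards.

**13 ⇒ 10 (C7a–C7 bond, opening of the temporary ring).** The carbocycle is opened between the pyridine carbon C7a and the ketone carbon C7, which is restored to the lactone carbonyl of a 1,3-dioxolan-4-one. This cut is preferred to the C5–C6 (aldol) cut because it never makes C6 planar. The forward reaction is an intramolecular acylation of arylmagnesium 11 (5-exo-trig). The hemiketal 12 then ejects pivalaldehyde, so the auxiliary ring is removed in the step that closes the target ring.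

**10 ⇒ 7 + 6 (C4a–C5 bond, key step).** The C5 carbinol is cut from the pyridine. This returns 2,5-dibromopyridine 7, lithiated at C4 to give 8, and the α-keto ester 6. The alternative cut at the same carbon, C5–CO2Me, would need a carboxyl anion equivalent and extra steps. The forward reaction must add 8 to the ketone of 6 only, on the face dictated by the adjacent quaternary carbon, and alkoxide 9 must be capped at once.

**6 ⇒ 3 + 4 and 3 ⇒ 1 + 2 (C5–C6 bond, acetal).** The keto ester is the C-acylation product of lithium enolate 5 with methyl chlorooxoacetate 4. The dioxolanone 3 is the cis pivalaldehyde acetal of (R)-lactic acid 1 with 2. The acetal carbon keeps the stereochemical information while C6 is planar and returns it on acylation (self-regeneration of stereocentres). This makes C6 quaternary from a cheap chiral-pool acid in two steps.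

**21 ⇒ 20 ⇒ 19 ⇒ 18 ⇒ 15 + 16 (side chain).** The terminal alkyne comes from enal 20 by one-carbon homologation. The trisubstituted (E)-alkene comes from a Wittig reaction of ylide 16 with aldehyde 17, which is made in the flask from (S)-2-methylbutan-1-ol 15.

## Roads not taken

**Alternative 1:** the most obvious cut is C5–C6, the aldol bond. The precursor would be diketone A1, a pyridine carrying a 2-acetoxypropanoyl group next to a methoxalyl group. The forward step is an intramolecular aldol of the α-acetoxy ketone enolate onto the keto ester (5-enolendo-exo-trig).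
- Enolisation erases C6, so all chirality would have to come from an external catalyst that controls two quaternary centres in one closure, for which no close model exists.
- The closure is reversible under the base that effects it.
- The cis-diol epimer would pass its acetyl group to O5 and drain the equilibrium.
- A1 needs two different acyl groups on neighbouring pyridine carbons, and the keto ester forbids the organometallic step that would install the second.
- The chosen plan forms the same bond while the acetal holds C6.

**Alternative 2:** a biogenetic-type ring contraction. The ester carbon and C5 are traced back to a six-membered ring: hydroxyquinone A2 is oxidised at C7 to the acetoxy trione A3, and a benzilic ester rearrangement with methoxide (the ring contraction of the Hooker oxidation) gives the bromo core A4.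
- A2 needs oxygen at C6 and methyl at C7 of the isoquinolinedione, the reverse of the position at which nucleophiles enter such quinones, so the run-up is long.
- The C7 stereocentre would come from an enantioselective oxidation of a hydroxyquinone, which has no close model.
- Methoxide is incompatible with a tertiary acetate flanked by two ketones (acyl transfer, retro-Claisen).
- The stepwise retro-Claisen/aldol pathway passes through a planar C7 enolate and would racemise.
- C5 would be set only by a puckering preference during the 1,2-shift.

**Alternative 3:** build the pyridine last by [2+2+2] cyclotrimerisation of diyne A5 with dienyl nitrile A6, for example with CpCo(CO)2. This forms C1–N2, C3–C4 and C4a–C7a.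
- A5 already contains both quaternary stereocentres, so the hard part is not simplified.
- The nitrile must insert with nitrogen next to the ynone terminus, and two terminal alkynes of similar size give no basis for that regiocontrol.
- A5 is a β-hydroxy ynone and prone to retro-aldol cleavage.
- The conjugated nitrile offers further π-bonds to the metal.

Key step: step 3

## Steps

**Step 1**
Reactants: 1 (R)-lactic acid; 2 pivalaldehyde
Product: 3 (2R,5R)-2-tert-butyl-5-methyl-1,3-dioxolan-4-one (cis)
Conditions: TsOH·H2O (cat.), H2SO4 (cat.), pentane, reflux, water separator; recrystallisation at −78 °C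
Reagents that add atoms: none
Why: Acid-catalysed acetalisation of the α-hydroxy acid; the cis acetal (tert-butyl and methyl on the same face) is the favoured, crystalline isomer, and its new acetal centre stores the configuration of the lactate carbon for step 2.

**Step 2**
Reactants: 3 (2R,5R)-2-tert-butyl-5-methyl-1,3-dioxolan-4-one; 4 methyl chlorooxoacetate
Product: 6 methyl 2-[(2R,4S)-2-tert-butyl-4-methyl-5-oxo-1,3-dioxolan-4-yl]-2-oxoacetate, via lithium enolate 5 (not isolated)
Conditions: LiN(iPr)2, THF, −78 °C; cannulation into 4, THF, −78 °C; AcOH quench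
Reagents that add atoms: none
Why: C-acylation of an ester-type lithium enolate by an acid chloride; the electrophile enters anti to the tert-butyl group, so the acyl group takes the place of the former hydrogen and the future C6 becomes quaternary with defined configuration. Inverse addition keeps the enolate away from the product ketone.

**Step 3**
Reactants: 7 2,5-dibromopyridine; 6 methyl 2-[(2R,4S)-2-tert-butyl-4-methyl-5-oxo-1,3-dioxolan-4-yl]-2-oxoacetate
Product: 10 methyl (2R)-2-[(2R,4S)-2-tert-butyl-4-methyl-5-oxo-1,3-dioxolan-4-yl]-2-(2,5-dibromopyridin-4-yl)-2-[(trimethylsilyl)oxy]acetate, via aryllithium 8 (not isolated), via lithium alkoxide 9 (not isolated)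
Conditions: LiN(iPr)2, THF, −78 °C; 6, −78 °C; Me3SiCl, −78 to −20 °C
Reagents that add atoms: chlorotrimethylsilane, C[Si](C)(C)Cl
Why: LiN(iPr)2 removes H4 of 7, the ring proton next to the 5-bromine, and at −78 °C aryllithium 8 adds to the ketone carbonyl of 6, the most electrophilic of its three carbonyl groups, before halogen migration can set in; alkoxide 9 is capped in the same flask as its silyl ether. The closest known reaction type is the 1,2-addition of aryllithium and Grignard reagents to α-keto esters that carry an α-oxygenated stereocentre, combined with lactic acid pivalaldehyde acetals as carriers of chirality. No ring is closed here: the step forms the C4a–C5 bond and leaves the 5-bromine ortho to it for the 5-exo closure of step 4. C6 is carried, not created: it was fixed in step 2 and is quaternary, so it cannot erode. The new stereocentre C5 should be controlled by C6 in a non-chelated transition state of the polar Felkin–Anh or Cornforth type, since lithium in THF binds the acetal-type ring oxygen poorly: the C6–O bond lies anti to the incoming aryl group, the methoxycarbonyl group sits beside the ring carbonyl carbon (planar, tied back in the ring, smaller than methyl), and the aryl group enters past that carbon. This places O5 on the side of the C6 methyl group and CO2Me on the side of O6, which is (R) at C5 and, after ring closure, the trans arrangement of O5 and O6. The step needs chemoselectivity (ketone over lactone and ester, secured by the adjacent ester), regioselective metalation (secured by the ortho bromine) and face selectivity (secured by the rigid dioxolanone); silylation blocks the retro-aldol path and marks O5 for later differentiation from O6.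

**Step 4**
Reactants: 10 methyl (2R)-2-[(2R,4S)-2-tert-butyl-4-methyl-5-oxo-1,3-dioxolan-4-yl]-2-(2,5-dibromopyridin-4-yl)-2-[(trimethylsilyl)oxy]acetate
Product: 13 methyl (5R,6S)-3-bromo-6-hydroxy-6-methyl-7-oxo-5-[(trimethylsilyl)oxy]-6,7-dihydro-5H-cyclopenta[c]pyridine-5-carboxylate, via arylmagnesium chloride 11 (not isolated), via magnesium hemiketal 12 (not isolated)
Conditions: iPrMgCl·LiCl, THF, −40 to 0 °C; aq. NH4Cl
Reagents that add atoms: none
Why: Bromine–magnesium exchange should take place at the 5-bromide, the position that exchanges in 2,5-dibromopyridines, and 11 attacks the dioxolanone carbonyl in a 5-exo-trig acyl substitution (Parham-type cyclisation); closure onto the methyl ester would need a four-membered ring. Hemiketal 12 collapses to the C7 ketone with loss of pivalaldehyde, which uncovers O6–H; both stereocentres are quaternary and untouched.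

**Step 5**
Reactants: 13 methyl (5R,6S)-3-bromo-6-hydroxy-6-methyl-7-oxo-5-[(trimethylsilyl)oxy]-6,7-dihydro-5H-cyclopenta[c]pyridine-5-carboxylate
Product: 14 methyl (5R,6S)-6-acetoxy-3-bromo-6-methyl-7-oxo-5-[(trimethylsilyl)oxy]-6,7-dihydro-5H-cyclopenta[c]pyridine-5-carboxylate
Conditions: Ac2O, DMAP, Et3N, CH2Cl2, 25–40 °C
Reagents that add atoms: acetic anhydride, CC(=O)OC(C)=O
Why: DMAP-catalysed acylation of a tertiary α-ketol; O6–H is the only free hydroxyl, no C5 alkoxide can form, and the trans arrangement of O5 and O6 excludes silyl or acyl migration.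

**Step 6**
Reactants: 15 (S)-2-methylbutan-1-ol; 16 ethyl 2-(triphenyl-λ5-phosphanylidene)propanoate
Product: 18 ethyl (2E,4S)-2,4-dimethylhex-2-enoate, via (S)-2-methylbutanal 17 (not isolated)
Conditions: TEMPO (cat.), PhI(OAc)2, CH2Cl2, rt; then 16, rt to 40 °C
Reagents that add atoms: none
Why: Oxidation under non-basic conditions gives the configurationally labile α-branched aldehyde, which is trapped in the same flask by the stabilised ylide (Wittig reaction); the trisubstituted enoate should form as the (E) isomer.

**Step 7**
Reactants: 18 ethyl (2E,4S)-2,4-dimethylhex-2-enoate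
Product: 19 (2E,4S)-2,4-dimethylhex-2-en-1-ol
Conditions: iBu2AlH, CH2Cl2, −78 °C; aq. potassium sodium tartrate
Reagents that add atoms: none
Why: 1,2-Reduction of an enoate to the allylic alcohol; the alkene geometry and the allylic stereocentre are not involved.

**Step 8**
Reactants: 19 (2E,4S)-2,4-dimethylhex-2-en-1-ol
Product: 20 (2E,4S)-2,4-dimethylhex-2-enal
Conditions: MnO2, CH2Cl2, rt
Reagents that add atoms: none
Why: Selective oxidation of an allylic alcohol on the MnO2 surface under neutral conditions, which spare the γ-stereocentre and the (E) geometry.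

**Step 9**
Reactants: 20 (2E,4S)-2,4-dimethylhex-2-enal
Product: 21 (3E,5S)-3,5-dimethylhept-3-en-1-yne
Conditions: Me3SiCHN2, n-BuLi, THF, −78 °C to rt
Reagents that add atoms: (trimethylsilyl)diazomethane, C[Si](C)(C)C=[N+]=[N-]
Why: Colvin rearrangement: lithiated (trimethylsilyl)diazomethane adds to the aldehyde, Peterson elimination and loss of N2 give an alkylidene carbene, and a 1,2-hydrogen shift gives the terminal alkyne. Carbonyl addition at −78 °C should outrun γ-deprotonation, so the stereocentre is kept.

**Step 10**
Reactants: 21 (3E,5S)-3,5-dimethylhept-3-en-1-yne; 14 methyl (5R,6S)-6-acetoxy-3-bromo-6-methyl-7-oxo-5-[(trimethylsilyl)oxy]-6,7-dihydro-5H-cyclopenta[c]pyridine-5-carboxylate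
Product: 24 methyl (5R,6S)-6-acetoxy-3-[(1E,3E,5S)-3,5-dimethylhepta-1,3-dien-1-yl]-6-methyl-7-oxo-5-[(trimethylsilyl)oxy]-6,7-dihydro-5H-cyclopenta[c]pyridine-5-carboxylate, via alkenylzirconocene 22 (not isolated), via alkenylzinc chloride 23 (not isolated)
Conditions: 21, Cp2Zr(H)Cl, THF, rt; ZnCl2, 0 °C; 14, Pd(PPh3)4 (5 mol %), rt to 40 °C
Reagents that add atoms: none
Why: syn-Hydrozirconation of the terminal alkyne puts zirconium on C1 and fixes the (1E) geometry, and after transmetalation to zinc a Negishi coupling follows; zerovalent palladium inserts into the C–Br bond next to nitrogen. The alkenylzinc reagent does not add to the ketone or the esters, and the medium is neutral, so the masked aldol and the acetate are safe.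

**Step 11**
Reactants: 24 methyl (5R,6S)-6-acetoxy-3-[(1E,3E,5S)-3,5-dimethylhepta-1,3-dien-1-yl]-6-methyl-7-oxo-5-[(trimethylsilyl)oxy]-6,7-dihydro-5H-cyclopenta[c]pyridine-5-carboxylate
Product: 25 methyl (5R,6S)-6-acetoxy-3-[(1E,3E,5S)-3,5-dimethylhepta-1,3-dien-1-yl]-5-hydroxy-6-methyl-7-oxo-6,7-dihydro-5H-cyclopenta[c]pyridine-5-carboxylate
Conditions: HF·pyridine, pyridine, THF, 0 °C
Reagents that add atoms: none
Why: Buffered fluoride cleavage of the tertiary trimethylsilyl ether; no base is present, so the freed aldol cannot revert, and the acetate stays on O6 because O5 is trans to it.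

## Compound list

1 | (R)-lactic acid | C[C@@H](O)C(=O)O | starting material
2 | pivalaldehyde | CC(C)(C)C=O | starting material
3 | (2R,5R)-2-tert-butyl-5-methyl-1,3-dioxolan-4-one | C[C@H]1O[C@@H](C(C)(C)C)OC1=O | intermediate
4 | methyl chlorooxoacetate | COC(=O)C(=O)Cl | starting material
5 | lithium (2R)-2-tert-butyl-5-methyl-1,3-dioxol-4-olate (lithium enolate, not isolated) | CC1=C(O[Li])O[C@H](C(C)(C)C)O1 | intermediate
6 | methyl 2-[(2R,4S)-2-tert-butyl-4-methyl-5-oxo-1,3-dioxolan-4-yl]-2-oxoacetate | COC(=O)C(=O)[C@]1(C)O[C@@H](C(C)(C)C)OC1=O | intermediate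
7 | 2,5-dibromopyridine | Brc1ccc(Br)nc1 | starting material
8 | 2,5-dibromo-4-lithiopyridine (aryllithium, not isolated) | [Li]c1cc(Br)ncc1Br | intermediate
9 | lithium alkoxide of methyl (2R)-2-[(2R,4S)-2-tert-butyl-4-methyl-5-oxo-1,3-dioxolan-4-yl]-2-(2,5-dibromopyridin-4-yl)-2-hydroxyacetate (not isolated) | COC(=O)[C@@](O[Li])(c1cc(Br)ncc1Br)[C@]1(C)O[C@@H](C(C)(C)C)OC1=O | intermediate
10 | methyl (2R)-2-[(2R,4S)-2-tert-butyl-4-methyl-5-oxo-1,3-dioxolan-4-yl]-2-(2,5-dibromopyridin-4-yl)-2-[(trimethylsilyl)oxy]acetate | COC(=O)[C@@](O[Si](C)(C)C)(c1cc(Br)ncc1Br)[C@]1(C)O[C@@H](C(C)(C)C)OC1=O | intermediate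
11 | arylmagnesium chloride from 10, magnesium on the former C5 of the pyridine (not isolated) | COC(=O)[C@@](O[Si](C)(C)C)(c1cc(Br)ncc1[Mg]Cl)[C@]1(C)O[C@@H](C(C)(C)C)OC1=O | intermediate
12 | magnesium hemiketal: ring-closed adduct with O–MgCl on C7 and the O–CH(tBu)–O bridge from C6 to C7 still closed (not isolated) | COC(=O)[C@@]1(O[Si](C)(C)C)c2cc(Br)ncc2[C@@]2(O[Mg]Cl)O[C@H](C(C)(C)C)O[C@@]12C | intermediate
13 | methyl (5R,6S)-3-bromo-6-hydroxy-6-methyl-7-oxo-5-[(trimethylsilyl)oxy]-6,7-dihydro-5H-cyclopenta[c]pyridine-5-carboxylate | Brc1cc2c(cn1)C(=O)[C@@](C)(O)[C@@]2(O[Si](C)(C)C)C(=O)OC | intermediate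
14 | methyl (5R,6S)-6-acetoxy-3-bromo-6-methyl-7-oxo-5-[(trimethylsilyl)oxy]-6,7-dihydro-5H-cyclopenta[c]pyridine-5-carboxylate | Brc1cc2c(cn1)C(=O)[C@@](C)(OC(C)=O)[C@@]2(O[Si](C)(C)C)C(=O)OC | intermediate
15 | (S)-2-methylbutan-1-ol | CC[C@H](C)CO | starting material
16 | ethyl 2-(triphenyl-λ5-phosphanylidene)propanoate | CCOC(=O)C(C)=P(c1ccccc1)(c1ccccc1)c1ccccc1 | starting material
17 | (S)-2-methylbutanal (not isolated) | CC[C@H](C)C=O | intermediate
18 | ethyl (2E,4S)-2,4-dimethylhex-2-enoate | CC[C@H](C)/C=C(C)/C(=O)OCC | intermediate
19 | (2E,4S)-2,4-dimethylhex-2-en-1-ol | CC[C@H](C)/C=C(C)/CO | intermediate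
20 | (2E,4S)-2,4-dimethylhex-2-enal | CC[C@H](C)/C=C(C)/C=O | intermediate
21 | (3E,5S)-3,5-dimethylhept-3-en-1-yne | CC[C@H](C)/C=C(C)/C#C | intermediate
22 | chlorobis(cyclopentadienyl)[(1E,3E,5S)-3,5-dimethylhepta-1,3-dien-1-yl]zirconium (not isolated) | CC[C@H](C)/C=C(C)/C=C/[Zr](Cl)(C1C=CC=C1)C1C=CC=C1 | intermediate
23 | chloro[(1E,3E,5S)-3,5-dimethylhepta-1,3-dien-1-yl]zinc (not isolated) | CC[C@H](C)/C=C(C)/C=C/[Zn]Cl | intermediate
24 | methyl (5R,6S)-6-acetoxy-3-[(1E,3E,5S)-3,5-dimethylhepta-1,3-dien-1-yl]-6-methyl-7-oxo-5-[(trimethylsilyl)oxy]-6,7-dihydro-5H-cyclopenta[c]pyridine-5-carboxylate | CC[C@H](C)/C=C(C)/C=C/c1cc2c(cn1)C(=O)[C@@](C)(OC(C)=O)[C@@]2(O[Si](C)(C)C)C(=O)OC | intermediate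
25 | methyl (5R,6S)-6-acetoxy-3-[(1E,3E,5S)-3,5-dimethylhepta-1,3-dien-1-yl]-5-hydroxy-6-methyl-7-oxo-6,7-dihydro-5H-cyclopenta[c]pyridine-5-carboxylate | CC[C@H](C)/C=C(C)/C=C/c1cc2c(cn1)C(=O)[C@@](C)(OC(C)=O)[C@@]2(O)C(=O)OC | target

## Step count and least certain steps

Total: 11 steps. Longest linear sequence: 7 steps (1, 2, 3, 4, 5, 10, 11); the side chain (steps 6 to 9) joins at step 10.

**Step 3 (key step).** The face selectivity at C5 is an expectation from a transition-state model, not a certainty.
- Lithium chelation between the ketone oxygen and the ring oxygen or lactone carbonyl would favour the other face and give poor or inverted selectivity.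
- Retro-aldol reversion of alkoxide 9 before silylation would let the C5 epimers equilibrate.
- Bromine migration in 8 above −70 °C would scramble the substitution pattern.

Fallback: form the C5–C6 bond instead of the C4a–C5 bond. It sets out from 7 and 3 and returns at 10.
- Lithiate 7 as before and quench with dimethyl oxalate to give methyl 2-(2,5-dibromopyridin-4-yl)-2-oxoacetate F1.
- Convert 3 with LiN(iPr)2 and Me3SiCl into (2R)-2-tert-butyl-5-methyl-4-[(trimethylsilyl)oxy]-1,3-dioxole F2.
- A TiCl4-mediated Mukaiyama aldol of F2 with F1 (attack anti to tert-butyl, open transition state on the chelated keto ester) gives methyl (2R)-2-[(2R,4S)-2-tert-butyl-4-methyl-5-oxo-1,3-dioxolan-4-yl]-2-(2,5-dibromopyridin-4-yl)-2-hydroxyacetate F3, which is silylated to 10.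
- This is an independent stereo-determining event and is not guaranteed to favour the required epimer; the lithium aldol of 5 with F1 is a third variant, though a closed chair transition state with the aryl group equatorial would favour the wrong C5 epimer.

**Step 2.** O-acylation of enolate 5 may compete, the enolate may add to the product ketone, and the β-keto lactone may cleave (retro-Claisen) during a basic work-up.

Fallback, from 3 back to 6: aldol addition of 5 to methyl glyoxylate gives methyl 2-[(2R,4S)-2-tert-butyl-4-methyl-5-oxo-1,3-dioxolan-4-yl]-2-hydroxyacetate F4 (either carbinol epimer), and Dess–Martin oxidation gives 6.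

**Step 4.** Exchange may take place in part at the 2-bromide, the hindered 5-bromide may exchange slowly so that iPrMgCl attacks the lactone or ester, or the crowded arylmagnesium may cyclise incompletely.

Fallback: differentiate the halogens by identity, not by position. It sets out from 6 and returns at 24.
- Use 5-bromo-2-chloropyridine F5 in step 3 to give the chloro analogue of 10, methyl (2R)-2-(5-bromo-2-chloropyridin-4-yl)-2-[(2R,4S)-2-tert-butyl-4-methyl-5-oxo-1,3-dioxolan-4-yl]-2-[(trimethylsilyl)oxy]acetate F6.
- Bromine–lithium exchange of its single bromide (n-BuLi, −100 °C, Parham conditions) and cyclisation give methyl (5R,6S)-3-chloro-6-hydroxy-6-methyl-7-oxo-5-[(trimethylsilyl)oxy]-6,7-dihydro-5H-cyclopenta[c]pyridine-5-carboxylate F7.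
- Acetylation gives methyl (5R,6S)-6-acetoxy-3-chloro-6-methyl-7-oxo-5-[(trimethylsilyl)oxy]-6,7-dihydro-5H-cyclopenta[c]pyridine-5-carboxylate F8.
- Negishi coupling of F8 with 23, using a catalyst suited to chloropyridines (Pd2(dba)3 with a biarylphosphine), gives 24.

**Step 5.** Acylation of the crowded tertiary α-ketol may be slow, and forcing conditions may remove the silyl group and acetylate O5 as well.

Fallback, from 10 directly to 14 with no new compound: after the ring closure of step 4, warm the mixture so that 12 collapses, then trap the magnesium alkoxide on O6 in the same flask with acetic anhydride. This acylates an alkoxide rather than a neutral hindered alcohol and bypasses 13.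

**Step 10.** Residual Cp2Zr(H)Cl may reduce the ketone of 14, ZnCl2 may cleave the silyl ether early, or the diene geometry may be partly lost.

Fallback: a tin-based coupling. It sets out from 21 and returns at 24.
- Hydrozirconation of 21 followed by Bu3SnCl gives tributyl[(1E,3E,5S)-3,5-dimethylhepta-1,3-dien-1-yl]stannane F9, which is isolated.
- Stille coupling of F9 with 14 (Pd2(dba)3, P(2-furyl)3, CuI, DMF, 40–50 °C) gives 24 without any hydride or Lewis acid present.

## Further compounds

F1 | step 3 | methyl 2-(2,5-dibromopyridin-4-yl)-2-oxoacetate | COC(=O)C(=O)c1cc(Br)ncc1Br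
F2 | step 3 | (2R)-2-tert-butyl-5-methyl-4-[(trimethylsilyl)oxy]-1,3-dioxole | CC1=C(O[Si](C)(C)C)O[C@H](C(C)(C)C)O1
F3 | step 3 | methyl (2R)-2-[(2R,4S)-2-tert-butyl-4-methyl-5-oxo-1,3-dioxolan-4-yl]-2-(2,5-dibromopyridin-4-yl)-2-hydroxyacetate | COC(=O)[C@@](O)(c1cc(Br)ncc1Br)[C@]1(C)O[C@@H](C(C)(C)C)OC1=O
F4 | step 2 | methyl 2-[(2R,4S)-2-tert-butyl-4-methyl-5-oxo-1,3-dioxolan-4-yl]-2-hydroxyacetate (either carbinol epimer) | COC(=O)C(O)[C@]1(C)O[C@@H](C(C)(C)C)OC1=O
F5 | step 4 | 5-bromo-2-chloropyridine | Clc1ccc(Br)cn1
F6 | step 4 | methyl (2R)-2-(5-bromo-2-chloropyridin-4-yl)-2-[(2R,4S)-2-tert-butyl-4-methyl-5-oxo-1,3-dioxolan-4-yl]-2-[(trimethylsilyl)oxy]acetate | COC(=O)[C@@](O[Si](C)(C)C)(c1cc(Cl)ncc1Br)[C@]1(C)O[C@@H](C(C)(C)C)OC1=O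
F7 | step 4 | methyl (5R,6S)-3-chloro-6-hydroxy-6-methyl-7-oxo-5-[(trimethylsilyl)oxy]-6,7-dihydro-5H-cyclopenta[c]pyridine-5-carboxylate | Clc1cc2c(cn1)C(=O)[C@@](C)(O)[C@@]2(O[Si](C)(C)C)C(=O)OC
F8 | step 4 | methyl (5R,6S)-6-acetoxy-3-chloro-6-methyl-7-oxo-5-[(trimethylsilyl)oxy]-6,7-dihydro-5H-cyclopenta[c]pyridine-5-carboxylate | Clc1cc2c(cn1)C(=O)[C@@](C)(OC(C)=O)[C@@]2(O[Si](C)(C)C)C(=O)OC
F0 | step 5 | none | none
F9 | step 10 | tributyl[(1E,3E,5S)-3,5-dimethylhepta-1,3-dien-1-yl]stannane | CC[C@H](C)/C=C(C)/C=C/[Sn](CCCC)(CCCC)CCCC
A1 | alternative 1 | methyl 2-[5-(2-acetoxypropanoyl)-2-bromopyridin-4-yl]-2-oxoacetate (racemic) | COC(=O)C(=O)c1cc(Br)ncc1C(=O)C(C)OC(C)=O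
A2 | alternative 2 | 3-bromo-6-hydroxy-7-methylisoquinoline-5,8-dione | CC1=C(O)C(=O)c2cc(Br)ncc2C1=O
A3 | alternative 2 | (7R)-7-acetoxy-3-bromo-7-methylisoquinoline-5,6,8(7H)-trione | O=C1c2cnc(Br)cc2C(=O)C(=O)[C@]1(C)OC(C)=O
A4 | alternative 2 | methyl (5R,6S)-6-acetoxy-3-bromo-5-hydroxy-6-methyl-7-oxo-6,7-dihydro-5H-cyclopenta[c]pyridine-5-carboxylate | Brc1cc2c(cn1)C(=O)[C@@](C)(OC(C)=O)[C@@]2(O)C(=O)OC
A5 | alternative 3 | methyl (2R,3S)-3-acetoxy-2-ethynyl-2-hydroxy-3-methyl-4-oxohex-5-ynoate | C#CC(=O)[C@@](C)(OC(C)=O)[C@](O)(C#C)C(=O)OC
A6 | alternative 3 | (2E,4E,6S)-4,6-dimethylocta-2,4-dienenitrile | CC[C@H](C)/C=C(C)/C=C/C#N
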